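Its constants were drawn at random within sensible limits; the run is a simulation.

3 questions stand on this flask, and one time answers them.

    starting material + reagent in the reaction phase → product (k1 = 1.2 M⁻¹ min⁻¹)
    reagent in the reaction phase ⇌ reagent in the second phase, rate k2*([reagent in the reaction phase] - [reagent in the second phase]/K2) per volume of the first phase (K2 = 0.80, k2 = 0.095 min⁻¹)
    2 starting material → homo dimer (k3 = 0.050 M⁻¹ min⁻¹)

starting material 1.2 M; reagent in the second phase 1.20 M; time 30 min; volume of the second phase over the first 0.50

- percentages count the starting material that a species holds: one homo dimer counts as two
- a doubled species enters its step squared and goes two at a time
- in the second phase: reagent in the second phase; everything else is in the first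
- charges count per volume of the first phase; a concentration in a rate is the amount of a species over the volume of its own phase; every rate counts per litre of the first phase
- run time (flask): 30 min

- product at 30 min, in percent of the starting material charged
- the change that raises the amount of product at 30 min, in percent of the starting material charged most ("none" if none brings more than 2 percentage points) (violet / blue / none)
- amount of product at 30 min, in percent of the starting material charged, after blue

Write s for the fraction of the starting material still there, and build the flask up.

1. Main step alone, with the reagent placed in the reaction phase. The charges are equal, so s = 1/(1 + k₁cₐt), which leaves 2.26% at 30 min.

2. Add the passage. The reaction phase uses reagent within about 0.694 min, faster than the passage delivers it. The passage is therefore the rate-limiting step, and the second phase drains with the drain time 4.21 min, the partition ratio times the volume ratio over the transfer coefficient. Equal charges make s follow it: s = exp(−t/τ), or 0.0804% at 30 min.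

3. Add the dimer, at both ends. While reagent builds up, s stands near its full value for that first wait, which costs 8.33%. Along the decay, the integral of s squared costs 25.3%. Joined, d = 33.6%. The loss lowers its own s, so I read d as dimer against product, and y = 1/(1 + d) = 74.9%.

4. Blue shortens τ to 2.10 min, so d = 0.210 and the product is 82.7%.

5. Violet keeps τ, but in this reckoning s reaches zero at τ ln 2. Integrating to there gives d = 0.181. The better change is violet.

The forecast gave 78%, then 83% after blue, just above my figure, and chose violet: “Violet gives a larger feed term than blue”.

The simulation gives 75.4%, 81.2% after blue, and violet as best, with 8.9 percentage points against 5.8 points for blue.

In this flask, the transfer has done half of its turnover by 2.82 min, against τ ln 2 = 2.92 min. At 2.82 min, the reagent in the reaction phase has a half-life of 0.98 min by the main step, shorter than that drain half-life, and is made 1.08 times as fast as it is used up.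

Read the same flask at 12 min, and τ leaves s = 5.78%. The computed starting material there is 4.60%.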